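The numbers in the tables come from a simulation for substances that don't exist, and the scatter is random.

Read an exchange ladder at rest by one ratio, not by its clocks.

all flasks: starting complex 10 mM (in portions, 3)
- violet: incoming ligand 7.5 mM; protic impurity 2 mM; run made earlier; portions every 80 s
- ochre: incoming ligand 30 mM; protic impurity 2 mM; run made earlier; portions every 80 s
- flask: incoming ligand 15.0 mM; protic impurity 2.00 mM; the portions of starting complex follow each other after 80 s, the first at the start; time 1.5 h

| run | time / min | complex with two exchanged / % | complex with one exchanged / % |
|---|---|---|---|
| violet | 8.00 | 2.4 | 21.9 |
| violet | 25.0 | 3.8 | 21.8 |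
| violet | 40.0 | 3.4 | 21.4 |
| violet | 60.0 | 3.0 | 21.7 |
| violet | 90.0 | 2.9 | 21.5 |
| ochre | 8.00 | 18.7 | 37.2 |
| ochre | 25.0 | 17.0 | 37.2 |
| ochre | 40.0 | 15.5 | 37.3 |
| ochre | 60.0 | 15.6 | 36.4 |
| ochre | 90.0 | 16.2 | 37.6 |

(standard deviation of a reading: 0.5 percentage points)

- what was read earlier has a scatter of 0.5 percentage points, one standard deviation
- on the list of suspects stand: complex with two exchanged + incoming ligand <-> leaving ligand + complex with three exchanged; complex with one exchanged + incoming ligand <-> leaving ligand + complex with two exchanged; starting complex + incoming ligand <-> leaving ligand + complex with one exchanged; protic impurity + incoming ligand -> quenched reagent; incoming ligand <-> dormant form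
- the reaction counts as stopped when no species that holds the starting complex changes by six tenths of a point or more over the second half of the time

1. which holds at 1.5 h: what has brought the reaction to rest, or that it has not come to rest (all of the starting complex has reacted / the incoming ligand has run out first / it is still moving / forward and back rates have come level)
2. how much complex with two exchanged there is at 1.5 h, in percent of the starting complex charged
3. how much complex with one exchanged there is at 1.5 h, in percent of the starting complex charged

Take the readings from 40.0 min on, where both runs lie nearly flat. Violet holds 21.5% of complex with one exchanged and 3.10% of complex with two exchanged; ochre holds 37.1% and 15.8%. Each exchange releases one leaving ligand, so violet has released 2.77 mM and ochre 6.86 mM. Assume that the protic impurity quenches its equal of incoming ligand, and leave out the unread complex with three exchanged. Then r stands at 0.983 in violet and 3.08 in ochre: r is the pool ratio, unused incoming ligand per leaving ligand released.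

At balance, each rung's ratio is a constant times r. Let A be one-exchanged over starting complex, divided by r: violet reads 0.291, ochre 0.256. Let B be two-exchanged over one-exchanged, divided by r: violet reads 0.146, ochre 0.138. Freeze the means, 0.273 and 0.142.

The flask's incoming ligand sits at the geometric mean of the two runs' charges, so try r = 1.74. That trial ladder releases 4.46 mM, and the balance then returns 1.91. Split the difference: r = 1.83. Commit to 30.7% of complex with one exchanged and 7.97% of complex with two exchanged, at rest by balance.

The weak link is counting unused ligand as free: the readings of complex with two exchanged in ochre fall 3.2 percentage points from 8.00 min to 40.0 min, against a scatter of 0.5 points. If that is ligand going dormant in first-order balance, free ligand is a fixed share of the pool, A and B absorb that share, and this reckoning needs no change on that account.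

The forecast says forward and back rates have come level, with 7.9% (6.8% to 9%) of complex with two exchanged and 30.6% (29% to 32.2%) of complex with one exchanged, holding that “Both runs therefore sit at equilibrium”.

The flask ends thus: forward and back rates have come level, with 8.08% of complex with two exchanged and 30.9% of complex with one exchanged.

    complex with two exchanged + incoming ligand ⇌ leaving ligand + complex with three exchanged (K = 0.0870, k = 2.10 M⁻¹ s⁻¹)
    complex with one exchanged + incoming ligand ⇌ leaving ligand + complex with two exchanged (K = 0.240, k = 0.250 M⁻¹ s⁻¹)
    starting complex + incoming ligand ⇌ leaving ligand + complex with one exchanged (K = 0.470, k = 0.410 M⁻¹ s⁻¹)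
    protic impurity + incoming ligand → quenched reagent (k = 5.70 M⁻¹ s⁻¹)
    incoming ligand ⇌ dormant form (K = 0.500, k = 6.50 × 10⁻⁴ s⁻¹)

This flask holds a mixture under thermodynamic control: a wait to 15.0 h and the portioning leave its conversion of starting complex unchanged. Now cut the starting complex to 4.0 mM, all else as in the flask. Starting from ochre's r = 3.08, a trial ladder in this neighbouring flask releases 2.86 mM; splitting the difference with the balance gives r = 3.32. That reckons to 38.8% of complex with one exchanged and 18.3% of complex with two exchanged. At 1.50 h the neighbouring flask stands at 37.9% of complex with one exchanged and 17.8% of complex with two exchanged.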